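## Structural features

Dielsianone is an achiral, unsymmetrical benzil: a 1,2-dione links a 4-methoxyphenyl ring (ring C) to C6 of a 2,2-dimethyl-2H-chromene. The chromene is a benzene ring (ring A: C4a, C5, C6, C7, C8, C8a) fused across C4a–C8a to a 2H-pyran (ring B: O1, C2 with two methyl groups, C3=C4). Ring A is pentasubstituted and every substituent is different: C4a carries the vinylic C4, C5 a free hydroxyl, C6 the dione, C7 the only hydrogen, C8 a methoxy group and C8a the ring oxygen O1. There is no stereocentre and no stereogenic double bond, so the problem is one of regiochemistry and functional group compatibility. Fragile groups are the 1,2-dione (benzilic acid rearrangement with hydroxide or alkoxide, condensation with amines), the electron-rich C3=C4 alkene (acid, electrophilic oxidants, light-induced ring opening) and the C5-OH/C8-OMe hydroquinone monoether (oxidation to a quinone once the phenol is free). The real difficulty lies in ring A: five contiguous, different substituents, three of them oxygens that must be told apart (phenol, methyl ether, cyclic ether), and the bond from C6 to the dione next to the phenol. The key step exploits the para relationship of C5–OH and C8–OMe together with the lone C–H at C7: a 4-methoxyphenol with one unsubstituted position next to the methoxy carbon is what a benzannulation of a methoxycarbene complex, CO and a terminal alkyne produces, and the O1–C8a=C4a unit is a ready-made cyclic enol ether.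

## Logic of the disconnections

17 back to 16. The C5 O–H bond is retraced to an O–Si bond. The C5 oxygen is para to the C8 methoxy group, and a free phenol of this kind would not survive the two oxidations that come before. Nothing is gained in skeleton, but the oxidations can be ordered freely. The forward step must unmask under neutral, non-basic conditions that leave the dione alone.

16 back to 15. The C3=C4 π bond is retraced to the C3–H and C4–H bonds. With ring B saturated, the O1–C8a=C4a unit can come from a stable cyclic enol ether; a fragment that already held C3=C4 would be a 2H-pyran, prone to electrocyclic ring opening, and the alkene would not survive the alkyne oxidation. The forward step must dehydrogenate only at the benzylic C4–H and its neighbour.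

15 back to 14. The two C=O bonds are retraced to one C≡C bond. The alkyne is the dione at the same carbon count, but linear, small and inert to organochromium chemistry. This removes the base- and nucleophile-sensitive dione from the ring-forming stage. The forward oxidation must stop at the dione and spare ring A and the C4 methylene.

14 back to 7 and 11 (key disconnection). Three bonds of ring A are cut: C7–C8, C5–C6 and C4a–C5 (and the O–Si bond). Ring A falls apart into the carbene carbon of 7 (C8 with its methoxy group), the enol ether carbons of 7 (C8a and C4a), one CO ligand (C5 and its oxygen) and the terminal triple bond of 11 (C6 and C7). This cut removes every regiochemical question of ring A at once and joins the ring C half in the same operation. The gain is from a pentasubstituted arene to a heterocyclic carbene complex and a linear diyne. The forward step demands that the alkyne inserts with its CH terminus at the carbene carbon, that only the terminal triple bond of 11 reacts, and that the new phenol is trapped before it is oxidised or adds to the neighbouring alkyne.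

7 back to 3 and 4. The bond between the carbene carbon and the enol ether carbon is cut, together with the O–CH3 bond. This reduces the complex to a simple cyclic enol ether and a metal carbonyl. The forward step demands selective metalation at the vinylic position next to oxygen.

3 back to 1 and 2. The O1–C2 and C3–C4 bonds of the dihydropyran are cut in a [4+2] sense. This leads to two bulk chemicals. The forward cycloaddition must pair the oxygen with the dimethyl-substituted carbon.

11 back to 10, then to 8 and 9. The C–Si bond and then the central sp–sp bond of the diyne are cut. The silyl group is needed only to make the bromoalkyne partner stable and the coupling selective for the unsymmetrical diyne.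

## Other disconnections considered

Alternative 1: The first plan that comes to mind decorates an existing benzene ring. It cuts the C6–C(=O) bond (Friedel–Crafts acylation) and ring B (chromene annulation), and puts in the second carbonyl last. In the forward sense, 4-methoxybenzene-1,3-diol A1 would be acylated with an arylacetic acid (BF3·OEt2) to deoxybenzoin A2. A2 would be annulated between its two oxygens with a C5 enal (condensation, then oxa-6π electrocyclisation) to chromene A3. The key step would be the SeO2 (Riley) oxidation of A3 to 17. In step count this plan is shorter than the chosen one, and that is conceded. It is set aside for three reasons: every position of ring A depends on directing effects and chelation rather than on connectivity; the annulation must form its C–C bond at the most hindered site of A2; and the last step heats a free, para-oxygenated phenol with an oxidant, where quinone formation competes. The chosen plan is convergent and fixes all six ring A positions in one bond-forming event.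

Alternative 2: A 1,3-acyl shift. The C6–C(=O) bond is cut and the acyl group is returned to the C5 oxygen. Chromenol A4 would be esterified with an aroylformyl chloride to aryl ester A5, and a photo-Fries rearrangement would carry the aroylformyl group to C6 to give 17 directly. The preference for the chosen plan is mechanistic. The aroylformyl radical of the photo-Fries pair loses CO readily, so an aryl ketone rather than the dione is expected. 2H-Chromenes ring-open under the same irradiation. The Lewis acid variant would attack the chromene alkene and the methyl ethers. In addition, A4 itself needs the annulation between the two oxygens of A1 without a blocking group, which is the unfavoured regiochemistry.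

Alternative 3: Deletion of one ring carbon. The target is seen as a 4-hydroxy-3-arylcoumarin that has lost its lactone carbon. The pyranocoumarin A6 would be hydroxylated at C3 (peracid or base and O2), the lactone opened and the resulting β-keto acid decarboxylated. The benzoin so formed would be oxidised to 17. This follows the likely biogenesis. It is not preferred on step economy and structure: A6 is heavier than the target and would be made from A3 by C-acylation with a carbonate, so a carbon is put in only to be taken out. The excision is also a cascade of four events on a substrate that carries the sensitive chromene and phenol, not one defensible operation.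

Key step: step 5

Remark on the chemistry: the target has no stereocentre, so no step needs stereocontrol; compound 3 is treated as not purchasable and is made in step 1.

## Route

Step 1
Reactants: 1 acrolein (prop-2-enal); 2 isobutylene (2-methylprop-1-ene)
Product: 3 2,2-dimethyl-3,4-dihydro-2H-pyran
Conditions: 2 (excess), hydroquinone (cat.), neat, autoclave, 190–200 °C
Reagents that add atoms: none
Why: Thermal hetero-Diels–Alder reaction with inverse electron demand between the 1-oxadiene 1 and the 1,1-disubstituted alkene 2, a known entry to 2,2-dialkyl-3,4-dihydro-2H-pyrans; the nucleophilic CH2 terminus of 2 bonds to the β-carbon of 1 and the oxygen to the carbon that carries the two methyl groups, so only the 2,2-dimethyl isomer is expected; excess 2 and the inhibitor hold back dimerisation and polymerisation of 1.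

Step 2
Reactants: 3 2,2-dimethyl-3,4-dihydro-2H-pyran; 4 hexacarbonylchromium, Cr(CO)6
Product: 7 pentacarbonyl[(6,6-dimethyl-5,6-dihydro-4H-pyran-2-yl)(methoxy)methylidene]chromium, via 6-lithio-2,2-dimethyl-3,4-dihydro-2H-pyran 5 (not isolated), via lithium acylchromate 6 (not isolated)
Conditions: t-BuLi, THF/pentane, −78 → 0 °C; then 4, Et2O, 0 °C → rt; then Me3OBF4, CH2Cl2, 0 °C
Reagents that add atoms: trimethyloxonium tetrafluoroborate, C[O+](C)C.F[B-](F)(F)F
Why: Fischer carbene synthesis: t-BuLi removes the vinylic hydrogen next to oxygen of the cyclic enol ether, the vinyllithium 5 adds to a CO ligand of 4, and O-methylation of acylmetalate 6 gives the alkoxycarbene complex of zerovalent chromium; the methyl group put on here is the C8 methoxy group of the target.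

Step 3
Reactants: 8 4-ethynylanisole (1-ethynyl-4-methoxybenzene); 9 (bromoethynyl)triisopropylsilane
Product: 10 triisopropyl[4-(4-methoxyphenyl)buta-1,3-diyn-1-yl]silane
Conditions: CuCl (cat.), NH2OH·HCl, n-BuNH2, H2O/CH2Cl2, 0 °C → rt
Reagents that add atoms: none
Why: Cadiot–Chodkiewicz coupling of the copper acetylide of 8 with the 1-bromoalkyne 9; NH2OH·HCl keeps copper monovalent, which suppresses oxidative homocoupling of 8, and the bulky silyl group keeps the unsymmetrical diyne stable.

Step 4
Reactants: 10 triisopropyl[4-(4-methoxyphenyl)buta-1,3-diyn-1-yl]silane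
Product: 11 1-(buta-1,3-diyn-1-yl)-4-methoxybenzene
Conditions: TBAF, wet THF, 0 °C; kept as a cold solution and used at once
Reagents that add atoms: none
Why: Fluoride-induced protodesilylation of an alkynylsilane; the terminal aryl diyne is sensitive when neat, so it should be kept in solution, cold and dark, and taken directly into step 5.

Step 5
Reactants: 7 pentacarbonyl[(6,6-dimethyl-5,6-dihydro-4H-pyran-2-yl)(methoxy)methylidene]chromium; 11 1-(buta-1,3-diyn-1-yl)-4-methoxybenzene
Product: 14 tert-butyl({8-methoxy-6-[(4-methoxyphenyl)ethynyl]-2,2-dimethyl-3,4-dihydro-2H-chromen-5-yl}oxy)dimethylsilane, via tricarbonylchromium complex of the free phenol 12 (not isolated), via tricarbonylchromium complex of the silyl ether 13 (not isolated)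
Conditions: 11 (1.5 equiv), TBSCl, i-Pr2NEt, CH2Cl2, 50 °C (sealed); then air, hν, Et2O, rt
Reagents that add atoms: tert-butyldimethylsilyl chloride, CC(C)(C)[Si](C)(C)Cl
Why: Dötz [3+2+1] benzannulation with in-flask silylation: thermal loss of a cis CO from 7 lets the terminal triple bond of 11 coordinate and insert to give an eta-1,eta-3 vinylcarbene in which the alkyne CH carbon is bonded to the former carbene carbon, CO insertion gives an eta-4 vinylketene, and 6π electrocyclisation onto the enol ether C=C followed by tautomerisation closes ring A (the only ring formed, by disrotatory closure of the dienylketene on the Cr(CO)3 template) to give phenol complex 12. Three C–C bonds form (C7–C8, C5–C6, C4a–C5) and every position of ring A is fixed by connectivity: C8 with its methoxy group from the carbene carbon, C8a–O1 and C4a from the enol ether, C5–OH from CO, C6 with the arylethynyl group and C7–H from the alkyne. The closest known reaction type is the benzannulation of alkenyl(methoxy)carbene chromium complexes made from lithiated cyclic enol ethers (dihydropyrans, glycals) with alkynes, which gives 8-alkoxychroman-5-ols, together with the benzannulation of 1,3-diynes, which leaves an alkynyl group next to the new hydroxyl. Regioselectivity rests on sterics in the vinylcarbene: the larger alkyne substituent ends next to the CO-derived carbon, and for a terminal alkyne (hydrogen against alkynyl) this preference is at its largest, so the arylethynyl group should appear at C6 and hydrogen at C7. Site selectivity rests on the much faster insertion of the unhindered terminal triple bond; the internal one, flanked by two aryl groups in the product, should not compete while 11 is in excess. Alkenyl carbene complexes give phenols rather than indenes or furans because the electrocyclisation needs no dearomatisation, and no stereocentre is formed. TBSCl and i-Pr2NEt silylate the acidic complexed phenol 12 to 13, which blocks oxidation to the quinone and addition of the phenol to the neighbouring alkyne, and air with light then frees 14 from Cr(CO)3.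

Step 6
Reactants: 14 tert-butyl({8-methoxy-6-[(4-methoxyphenyl)ethynyl]-2,2-dimethyl-3,4-dihydro-2H-chromen-5-yl}oxy)dimethylsilane
Product: 15 1-{5-[(tert-butyldimethylsilyl)oxy]-8-methoxy-2,2-dimethyl-3,4-dihydro-2H-chromen-6-yl}-2-(4-methoxyphenyl)ethane-1,2-dione
Conditions: KMnO4, NaHCO3, MgSO4, acetone/H2O, 0 °C → rt
Reagents that add atoms: potassium permanganate, [K+].[O-][Mn](=O)(=O)=O
Why: Permanganate oxidation of a diarylalkyne to a benzil through a cyclic manganate ester, with bicarbonate/MgSO4 buffering that should stop at the dione and spare the aryl silyl ether; at this stage the molecule holds no alkene and no free phenol, which is why the chromene double bond is installed only afterwards.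

Step 7
Reactants: 15 1-{5-[(tert-butyldimethylsilyl)oxy]-8-methoxy-2,2-dimethyl-3,4-dihydro-2H-chromen-6-yl}-2-(4-methoxyphenyl)ethane-1,2-dione
Product: 16 1-{5-[(tert-butyldimethylsilyl)oxy]-8-methoxy-2,2-dimethyl-2H-chromen-6-yl}-2-(4-methoxyphenyl)ethane-1,2-dione
Conditions: DDQ, 1,4-dioxane (dry), reflux
Reagents that add atoms: none
Why: DDQ dehydrogenation of a 2,2-dimethylchroman to the 2H-chromene: hydride abstraction from benzylic C4 gives a cation stabilised by O1 and the C5 oxygen, and loss of a C3 proton gives the C3=C4 bond; the quaternary C2 rules out further oxidation of ring B, and the silyl ether keeps the para-oxygenated ring A from being oxidised to a quinone.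

Step 8
Reactants: 16 1-{5-[(tert-butyldimethylsilyl)oxy]-8-methoxy-2,2-dimethyl-2H-chromen-6-yl}-2-(4-methoxyphenyl)ethane-1,2-dione
Product: 17 dielsianone, 1-(5-hydroxy-8-methoxy-2,2-dimethyl-2H-chromen-6-yl)-2-(4-methoxyphenyl)ethane-1,2-dione
Conditions: TBAF, AcOH, THF, 0 °C
Reagents that add atoms: none
Why: Fluoride cleavage of the aryl silyl ether, buffered with AcOH so that no free alkoxide or hydroxide meets the 1,2-dione (benzilic acid rearrangement); the freed C5 phenol is hydrogen-bonded to the C6 carbonyl, and the chromene and methyl ethers are untouched.

## Compound list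

1 | acrolein (prop-2-enal) | C=CC=O | starting material
2 | isobutylene (2-methylprop-1-ene) | CC(C)=C | starting material
3 | 2,2-dimethyl-3,4-dihydro-2H-pyran | CC1(C)CCC=CO1 | intermediate
4 | hexacarbonylchromium, Cr(CO)6 | O=C=[Cr](=C=O)(=C=O)(=C=O)(=C=O)=C=O | starting material
5 | 6-lithio-2,2-dimethyl-3,4-dihydro-2H-pyran | [Li]C1=CCCC(C)(C)O1 | intermediate (not isolated)
6 | lithium pentacarbonyl[(6,6-dimethyl-5,6-dihydro-4H-pyran-2-yl)carbonyl]chromate (lithium acylchromate) | [Li+].[O-]C(C1=CCCC(C)(C)O1)=[Cr](=C=O)(=C=O)(=C=O)(=C=O)=C=O | intermediate (not isolated)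
7 | pentacarbonyl[(6,6-dimethyl-5,6-dihydro-4H-pyran-2-yl)(methoxy)methylidene]chromium | COC(C1=CCCC(C)(C)O1)=[Cr](=C=O)(=C=O)(=C=O)(=C=O)=C=O | intermediate
8 | 4-ethynylanisole (1-ethynyl-4-methoxybenzene) | COc1ccc(C#C)cc1 | starting material
9 | (bromoethynyl)triisopropylsilane | CC(C)[Si](C#CBr)(C(C)C)C(C)C | starting material
10 | triisopropyl[4-(4-methoxyphenyl)buta-1,3-diyn-1-yl]silane | COc1ccc(C#CC#C[Si](C(C)C)(C(C)C)C(C)C)cc1 | intermediate
11 | 1-(buta-1,3-diyn-1-yl)-4-methoxybenzene | COc1ccc(C#CC#C)cc1 | intermediate
12 | tricarbonyl{eta-6-8-methoxy-6-[(4-methoxyphenyl)ethynyl]-2,2-dimethyl-3,4-dihydro-2H-chromen-5-ol}chromium (Cr(CO)3 bound to ring A, written as two parts) | COc1ccc(C#Cc2cc(OC)c3c(c2O)CCC(C)(C)O3)cc1.O=C=[Cr](=C=O)=C=O | intermediate (not isolated)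
13 | tricarbonylchromium complex of 14 (Cr(CO)3 bound to ring A, written as two parts) | COc1ccc(C#Cc2cc(OC)c3c(c2O[Si](C)(C)C(C)(C)C)CCC(C)(C)O3)cc1.O=C=[Cr](=C=O)=C=O | intermediate (not isolated)
14 | tert-butyl({8-methoxy-6-[(4-methoxyphenyl)ethynyl]-2,2-dimethyl-3,4-dihydro-2H-chromen-5-yl}oxy)dimethylsilane | COc1ccc(C#Cc2cc(OC)c3c(c2O[Si](C)(C)C(C)(C)C)CCC(C)(C)O3)cc1 | intermediate
15 | 1-{5-[(tert-butyldimethylsilyl)oxy]-8-methoxy-2,2-dimethyl-3,4-dihydro-2H-chromen-6-yl}-2-(4-methoxyphenyl)ethane-1,2-dione | COc1ccc(C(=O)C(=O)c2cc(OC)c3c(c2O[Si](C)(C)C(C)(C)C)CCC(C)(C)O3)cc1 | intermediate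
16 | 1-{5-[(tert-butyldimethylsilyl)oxy]-8-methoxy-2,2-dimethyl-2H-chromen-6-yl}-2-(4-methoxyphenyl)ethane-1,2-dione | COc1ccc(C(=O)C(=O)c2cc(OC)c3c(c2O[Si](C)(C)C(C)(C)C)C=CC(C)(C)O3)cc1 | intermediate
17 | dielsianone, 1-(5-hydroxy-8-methoxy-2,2-dimethyl-2H-chromen-6-yl)-2-(4-methoxyphenyl)ethane-1,2-dione | COc1ccc(C(=O)C(=O)c2cc(OC)c3c(c2O)C=CC(C)(C)O3)cc1 | target

## Step count and least certain steps

Total step count: 8. Longest linear sequence: 6 steps (1, 2, 5, 6, 7, 8; the diyne branch 3, 4, 5, 6, 7, 8 is equally long).

Step 5 (key step). The most likely failure is loss of the carbene complex and the diyne to non-productive paths before CO insertion: repeated alkyne insertion at chromium (oligomerisation of the terminal diyne), a second benzannulation at the internal triple bond of the first-formed product, or thermal self-reaction of the conjugated diyne at 50 °C. The fallback separates ring construction from the arylalkyne. It sets out from 7 and comes back at 14. Benzannulation of 7 with commercial 3,3-diethoxyprop-1-yne under the same silylating conditions should pass through the tricarbonylchromium complex of 6-(diethoxymethyl)-8-methoxy-2,2-dimethyl-3,4-dihydro-2H-chromen-5-ol F1 and the tricarbonylchromium complex of its silyl ether F2 (neither isolated). Air and light should then give tert-butyl{[6-(diethoxymethyl)-8-methoxy-2,2-dimethyl-3,4-dihydro-2H-chromen-5-yl]oxy}dimethylsilane F3. Mild acetal hydrolysis (PPTS, acetone/H2O) should give 5-[(tert-butyldimethylsilyl)oxy]-8-methoxy-2,2-dimethyl-3,4-dihydro-2H-chromene-6-carbaldehyde F4. One-carbon homologation by the Colvin rearrangement (Me3SiCHN2, LiN(i-Pr)2, THF, −78 → 0 °C) should give tert-butyl[(6-ethynyl-8-methoxy-2,2-dimethyl-3,4-dihydro-2H-chromen-5-yl)oxy]dimethylsilane F5. Sonogashira coupling of F5 with 4-iodoanisole (Pd(PPh3)2Cl2, CuI, Et3N) returns to 14.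

Step 6. The most likely failure is over-oxidation: cleavage of the dione to two carboxylic acids, or attack of permanganate on the electron-rich ring A after partial loss of the silyl group. The fallback reaches the dione in stages through the alkene and the diol. It sets out from 14 and comes back at 15. Semi-hydrogenation (H2, Pd/CaCO3–Pb(OAc)2, quinoline) should give tert-butyl({8-methoxy-6-[(Z)-2-(4-methoxyphenyl)ethenyl]-2,2-dimethyl-3,4-dihydro-2H-chromen-5-yl}oxy)dimethylsilane F6. Syn-dihydroxylation (OsO4 cat., NMO) should give racemic (1S,2R)-1-{5-[(tert-butyldimethylsilyl)oxy]-8-methoxy-2,2-dimethyl-3,4-dihydro-2H-chromen-6-yl}-2-(4-methoxyphenyl)ethane-1,2-diol F7, whose configuration is irrelevant. Double Swern oxidation ((COCl)2, DMSO, Et3N, −78 °C) of F7 gives 15.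

Step 7. The most likely failure is slow hydride abstraction from C4, because the lone pairs of O1 and the C5 oxygen are drawn towards the C6 acyl group; at the temperature then needed the quinone may instead strip the silyl group or attack ring A. The fallback replaces hydride abstraction by radical halogenation and elimination. It sets out from 15 and comes back at 16. Benzylic bromination (NBS, AIBN, PhCF3, 80 °C) should give racemic 1-{4-bromo-5-[(tert-butyldimethylsilyl)oxy]-8-methoxy-2,2-dimethyl-3,4-dihydro-2H-chromen-6-yl}-2-(4-methoxyphenyl)ethane-1,2-dione F8. Elimination of HBr with DBU (toluene, 60 °C) gives 16.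

Step 1. The most likely failure is low conversion with polymerisation of acrolein at the temperature that the unactivated alkene requires. The fallback builds the ring stepwise. It sets out from 1 and comes back at 3. Addition of HBr to 1 and acetalisation with ethylene glycol should give 2-(2-bromoethyl)-1,3-dioxolane F9. Its Grignard reagent (Mg, THF, below 30 °C) should open 2,2-dimethyloxirane at the CH2 carbon under CuI catalysis to give 5-(1,3-dioxolan-2-yl)-2-methylpentan-2-ol F10. Heating F10 with catalytic TsOH should give, by transacetalisation, racemic 2-[(6,6-dimethyloxan-2-yl)oxy]ethan-1-ol F11 in the flask, and this should lose ethylene glycol on distillation to give 3.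

## Further compounds

F1 | step 5 | tricarbonylchromium complex of 6-(diethoxymethyl)-8-methoxy-2,2-dimethyl-3,4-dihydro-2H-chromen-5-ol (Cr(CO)3 bound to ring A, written as two parts) | CCOC(OCC)c1cc(OC)c2c(c1O)CCC(C)(C)O2.O=C=[Cr](=C=O)=C=O
F2 | step 5 | tricarbonylchromium complex of tert-butyl{[6-(diethoxymethyl)-8-methoxy-2,2-dimethyl-3,4-dihydro-2H-chromen-5-yl]oxy}dimethylsilane (Cr(CO)3 bound to ring A, written as two parts) | CCOC(OCC)c1cc(OC)c2c(c1O[Si](C)(C)C(C)(C)C)CCC(C)(C)O2.O=C=[Cr](=C=O)=C=O
F3 | step 5 | tert-butyl{[6-(diethoxymethyl)-8-methoxy-2,2-dimethyl-3,4-dihydro-2H-chromen-5-yl]oxy}dimethylsilane | CCOC(OCC)c1cc(OC)c2c(c1O[Si](C)(C)C(C)(C)C)CCC(C)(C)O2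
F4 | step 5 | 5-[(tert-butyldimethylsilyl)oxy]-8-methoxy-2,2-dimethyl-3,4-dihydro-2H-chromene-6-carbaldehyde | O=Cc1cc(OC)c2c(c1O[Si](C)(C)C(C)(C)C)CCC(C)(C)O2
F5 | step 5 | tert-butyl[(6-ethynyl-8-methoxy-2,2-dimethyl-3,4-dihydro-2H-chromen-5-yl)oxy]dimethylsilane | C#Cc1cc(OC)c2c(c1O[Si](C)(C)C(C)(C)C)CCC(C)(C)O2
F6 | step 6 | tert-butyl({8-methoxy-6-[(Z)-2-(4-methoxyphenyl)ethenyl]-2,2-dimethyl-3,4-dihydro-2H-chromen-5-yl}oxy)dimethylsilane | COc1ccc(/C=C\c2cc(OC)c3c(c2O[Si](C)(C)C(C)(C)C)CCC(C)(C)O3)cc1
F7 | step 6 | racemic (1S,2R)-1-{5-[(tert-butyldimethylsilyl)oxy]-8-methoxy-2,2-dimethyl-3,4-dihydro-2H-chromen-6-yl}-2-(4-methoxyphenyl)ethane-1,2-diol (one enantiomer drawn) | O[C@H](c1ccc(OC)cc1)[C@@H](O)c1cc(OC)c2c(c1O[Si](C)(C)C(C)(C)C)CCC(C)(C)O2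
F8 | step 7 | racemic 1-{4-bromo-5-[(tert-butyldimethylsilyl)oxy]-8-methoxy-2,2-dimethyl-3,4-dihydro-2H-chromen-6-yl}-2-(4-methoxyphenyl)ethane-1,2-dione | COc1ccc(C(=O)C(=O)c2cc(OC)c3c(c2O[Si](C)(C)C(C)(C)C)C(Br)CC(C)(C)O3)cc1
F9 | step 1 | 2-(2-bromoethyl)-1,3-dioxolane | BrCCC1OCCO1
F10 | step 1 | 5-(1,3-dioxolan-2-yl)-2-methylpentan-2-ol | CC(C)(O)CCCC1OCCO1
F11 | step 1 | racemic 2-[(6,6-dimethyloxan-2-yl)oxy]ethan-1-ol | CC1(C)CCCC(OCCO)O1
A1 | alternative 1 | 4-methoxybenzene-1,3-diol | COc1ccc(O)cc1O
A2 | alternative 1 | 1-(2,4-dihydroxy-5-methoxyphenyl)-2-(4-methoxyphenyl)ethan-1-one | COc1ccc(CC(=O)c2cc(OC)c(O)cc2O)cc1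
A3 | alternative 1 | 1-(5-hydroxy-8-methoxy-2,2-dimethyl-2H-chromen-6-yl)-2-(4-methoxyphenyl)ethan-1-one | COc1ccc(CC(=O)c2cc(OC)c3c(c2O)C=CC(C)(C)O3)cc1
A4 | alternative 2 | 8-methoxy-2,2-dimethyl-2H-chromen-5-ol | COc1ccc(O)c2c1OC(C)(C)C=C2
A5 | alternative 2 | 8-methoxy-2,2-dimethyl-2H-chromen-5-yl 2-(4-methoxyphenyl)-2-oxoacetate | COc1ccc(C(=O)C(=O)Oc2ccc(OC)c3c2C=CC(C)(C)O3)cc1
A6 | alternative 3 | 4-hydroxy-6-methoxy-3-(4-methoxyphenyl)-8,8-dimethyl-2H,8H-pyrano[2,3-f]chromen-2-one | COc1ccc(C2=C(O)c3cc(OC)c4c(c3OC2=O)C=CC(C)(C)O4)cc1
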